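- Reduce this flask to one clock read from the earlier runs.

in all of them: Z 0.050 M
- noon: L 0.80 equiv (in portions, 2); G 1.2 mol%; run made earlier; portions every 15 s
- midnight: L 0.80 equiv (in portions, 2); G 1.9 mol%; run made earlier; portions every 15 s
- flask: L 0.800 equiv (in portions, 2); G 2.5 mol%; the portions of L follow each other after 15 s, the first at the start; time 12 min

| run | time / min | J / % | Z / % | E / % |
|---|---|---|---|---|
| noon | 2.00 | 35.3 | 53.8 | 13.4 |
| noon | 4.00 | 50.5 | 40.7 | 5.7 |
| noon | 6.00 | 61.5 | 35.7 | 4.3 |
| noon | 8.00 | 66.3 | 31.1 | 3.1 |
| noon | 10.0 | 70.4 | 27.6 | 2.9 |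
| midnight | 2.00 | 33.3 | 53.5 | 12.3 |
| midnight | 4.00 | 51.3 | 41.7 | 7.3 |
| midnight | 6.00 | 60.1 | 35.2 | 2.4 |
| midnight | 8.00 | 64.5 | 31.4 | 3.2 |
| midnight | 10.0 | 70.0 | 29.3 | 2.3 |

(scatter of a reading: 1 percentage point)

- the numbers in the tables scatter by 1 percentage point (one standard deviation)
- a reading or a percentage of E counts all its forms, free or not

- the largest share of what was charged as Z, at 12 min belongs to (J / Z / E)
- the largest share itself, whichever of these holds it, in percent of the Z charged

- The noon and midnight runs differed in G but read alike within the scatter, so I averaged them.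
- I took each Z lost to use one L, so L was the limiting reagent and, once both portions were in, [L] stayed 20.0% of the Z charged below [Z].
- For second-order loss, ln([Z]/[L]) climbs steadily. Mean [Z] read 41.2% at 4.00 min and 28.5% at 10.0 min.
- That slope gave the drain time, the inverse of the apparent second-order constant times the charged [Z]: τ = 2.18 min.
- First rung: the portions came 0.25 min apart, less than τ, so I treated L as charged at once.
- Next rung: at noon E read 13.4% at 2.00 min and 5.7% at 4.00 min, so E was a passing store.
- Next rung: J grew on the clock τ.
- Last rung: with [Z] nearing a floor equal to the gap, I expected [L] to fall by a factor e per tail time, τ divided by the gap, or 10.9 min. That was close to 12 min, so I expected Z above its floor.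
- Carrying the line to 12 min in the flask gave me [Z] = 26.6%. With E at its mean late reading of 2.60%, J came to 70.8%.
- The forecast gave J at 72%, above my figure, and held that “G does not limit the rate in this range”.
- The flask gave J at 72.8%, with Z at 26.2% and E at 1.07%.

    Z + L + G ⇌ E + G, rate k1*[Z]*[L]*[G] forward; the back reaction follows from the equilibrium constant (K = 13.0 /M, k = 1190 /M²/s)
    Z + L → J (k = 0.218 /M/s)
    X ⇌ E, rate k3*(cs3 - [E]) while solid is left; crystals form when [E] > cs3 (solubility = 31.0 mM, k = 0.449 /s)

- In this flask J led because E fell back to Z + L: the run without that return gave J 10.2% against 72.8%. In this flask 12 min was 5.50 τ, and the τ line's [Z] of 26.6% stood against 26.2%. A further flask, like this one but with 0.320 equiv of L, held [Z] at 68.5%. Multiplying that share by the exponential of minus its gap times 12 min over τ put L at 1.62% of its charge. That flask held 1.5% of its L.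

The readings are calculated for an exercise; scatter was added.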